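**Retrosynthetic overview**
- Last step: sixteen-fold O-demethylation with BBr3. Before it, one copper-catalysed 4+3 union makes the ring D–O–ring E bond.
- The other five diaryl ether bonds come from a "formyl relay": SNAr of a 2,6-dioxygenated phenoxide on a fluorobenzaldehyde, then Baeyer–Villiger (Dakin-type) excision of the formyl group. The activating group becomes the phenol oxygen for the next SNAr, so no protecting-group steps are needed.
- Ring D is an ortho-fluoro aldehyde. After SNAr with fragment ABC, its ortho formyl is turned into the ring D hydroxyl that carries the second arm, which fixes the 1,2-bis(aryloxy) pattern.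
- Order of ring joining (no ring is built; all seven benzene rings are bought): A→B→C→D; separately E→F→G from a para-bromo phenol; then the D–E union, oxidation on ring G, demethylation.

Assumption: the target has no stereocentre and its diaryl ether axes rotate freely, so it is achiral and "single enantiomer" needs no stereocontrol. The four arenes marked as starting materials are taken to be catalogue compounds.

**Route**

Step 1
Reactants: 1 2,4,6-trimethoxyphenol; 2 4-fluoro-2,6-dimethoxybenzaldehyde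
Product: 3 2,6-dimethoxy-4-(2,4,6-trimethoxyphenoxy)benzaldehyde
Conditions: Cs2CO3 (1.5 equiv), DMSO, 110 °C, argon
Reagents that add atoms: none
Why: SNAr (addition–elimination): fluoride is para to the formyl group, which stabilises the Meisenheimer adduct, and meta to both methoxy groups, so the electron-rich phenoxide displaces it; no stereocentre is formed.

Step 2
Reactants: 3 2,6-dimethoxy-4-(2,4,6-trimethoxyphenoxy)benzaldehyde
Product: 5 2,6-dimethoxy-4-(2,4,6-trimethoxyphenoxy)phenol, via AB aryl formate 4 (not isolated)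
Conditions: mCPBA (1.2 equiv), CH2Cl2, 0 °C to rt; then K2CO3 (cat.), MeOH, rt
Reagents that add atoms: mCPBA (3-chloroperoxybenzoic acid), O=C(OO)c1cccc(Cl)c1
Why: Baeyer–Villiger (Dakin-type) oxidation: the aryl group flanked by two ortho methoxy groups migrates in preference to hydrogen, and methanolysis of the formate frees the phenol where the next ether oxygen is needed; no stereocentre.

Step 3
Reactants: 5 2,6-dimethoxy-4-(2,4,6-trimethoxyphenoxy)phenol; 2 4-fluoro-2,6-dimethoxybenzaldehyde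
Product: 6 4-[2,6-dimethoxy-4-(2,4,6-trimethoxyphenoxy)phenoxy]-2,6-dimethoxybenzaldehyde
Conditions: Cs2CO3 (1.5 equiv), DMSO, 120 °C, argon
Reagents that add atoms: none
Why: Second SNAr of the relay, same para-formyl activation as step 1; exchange of the product aryloxy group by the same phenoxide is degenerate, so no scrambling; no stereocentre.

Step 4
Reactants: 6 4-[2,6-dimethoxy-4-(2,4,6-trimethoxyphenoxy)phenoxy]-2,6-dimethoxybenzaldehyde
Product: 8 4-[2,6-dimethoxy-4-(2,4,6-trimethoxyphenoxy)phenoxy]-2,6-dimethoxyphenol, via ABC aryl formate 7 (not isolated)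
Conditions: mCPBA (1.2 equiv), CH2Cl2, 0 °C to rt; then K2CO3 (cat.), MeOH, rt
Reagents that add atoms: mCPBA (3-chloroperoxybenzoic acid), O=C(OO)c1cccc(Cl)c1
Why: Baeyer–Villiger (Dakin-type) oxidation as in step 2, with aryl migration from the 2,6-dimethoxy-substituted formyl carbon and formate methanolysis; no stereocentre.

Step 5
Reactants: 9 5-fluoro-1,2,3-trimethoxybenzene
Product: 11 6-fluoro-2,3,4-trimethoxybenzaldehyde, via chloro(methoxy)methyl arene 10 (not isolated)
Conditions: Cl2CHOMe, TiCl4, CH2Cl2, 0 °C; then H2O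
Reagents that add atoms: dichloromethyl methyl ether, COC(Cl)Cl; water, O
Why: Rieche formylation (Friedel–Crafts type): the two free ring positions are equivalent, each para to one methoxy and ortho to another, so only one regioisomer can form; the racemic chloro ether is hydrolysed on quench and leaves no stereocentre.

Step 6
Reactants: 8 4-[2,6-dimethoxy-4-(2,4,6-trimethoxyphenoxy)phenoxy]-2,6-dimethoxyphenol; 11 6-fluoro-2,3,4-trimethoxybenzaldehyde
Product: 12 6-{4-[2,6-dimethoxy-4-(2,4,6-trimethoxyphenoxy)phenoxy]-2,6-dimethoxyphenoxy}-2,3,4-trimethoxybenzaldehyde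
Conditions: Cs2CO3 (2 equiv), DMSO, 130 °C, argon
Reagents that add atoms: none
Why: SNAr of an ortho-fluorobenzaldehyde: the ortho formyl group takes up the Meisenheimer charge and the attacked carbon has only one ortho substituent; activation is weaker than in step 1, hence the higher temperature; no stereocentre.

Step 7
Reactants: 12 6-{4-[2,6-dimethoxy-4-(2,4,6-trimethoxyphenoxy)phenoxy]-2,6-dimethoxyphenoxy}-2,3,4-trimethoxybenzaldehyde
Product: 14 6-{4-[2,6-dimethoxy-4-(2,4,6-trimethoxyphenoxy)phenoxy]-2,6-dimethoxyphenoxy}-2,3,4-trimethoxyphenol, via ABCD aryl formate 13 (not isolated)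
Conditions: mCPBA (1.2 equiv), CH2Cl2, 0 °C to rt; then K2CO3 (cat.), MeOH, rt
Reagents that add atoms: mCPBA (3-chloroperoxybenzoic acid), O=C(OO)c1cccc(Cl)c1
Why: Baeyer–Villiger (Dakin-type) oxidation: the formyl carbon lies between an aryloxy and a methoxy group and para to a methoxy, so the aryl migrates; the new hydroxyl is the ring D oxygen ortho to the ABC ether, the site of the second arm; no stereocentre.

Step 8
Reactants: 15 4-bromo-2,6-dimethoxyphenol; 2 4-fluoro-2,6-dimethoxybenzaldehyde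
Product: 16 4-(4-bromo-2,6-dimethoxyphenoxy)-2,6-dimethoxybenzaldehyde
Conditions: Cs2CO3 (1.5 equiv), DMSO, 120 °C, argon
Reagents that add atoms: none
Why: SNAr para to the formyl group as in step 1; the aryl bromide is not activated and is inert without a metal catalyst; no stereocentre.

Step 9
Reactants: 16 4-(4-bromo-2,6-dimethoxyphenoxy)-2,6-dimethoxybenzaldehyde
Product: 18 4-(4-bromo-2,6-dimethoxyphenoxy)-2,6-dimethoxyphenol, via bromo EF aryl formate 17 (not isolated)
Conditions: mCPBA (1.2 equiv), CH2Cl2, 0 °C to rt; then K2CO3 (cat.), MeOH, rt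
Reagents that add atoms: mCPBA (3-chloroperoxybenzoic acid), O=C(OO)c1cccc(Cl)c1
Why: Baeyer–Villiger (Dakin-type) oxidation as in step 2; the bromide is untouched by peracid; no stereocentre.

Step 10
Reactants: 18 4-(4-bromo-2,6-dimethoxyphenoxy)-2,6-dimethoxyphenol; 2 4-fluoro-2,6-dimethoxybenzaldehyde
Product: 19 4-[4-(4-bromo-2,6-dimethoxyphenoxy)-2,6-dimethoxyphenoxy]-2,6-dimethoxybenzaldehyde
Conditions: Cs2CO3 (1.5 equiv), DMSO, 120 °C, argon
Reagents that add atoms: none
Why: SNAr para to the formyl group as in step 1, which installs ring G with its formyl group as the latent central hydroxyl; no stereocentre.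

Step 11
Reactants: 14 6-{4-[2,6-dimethoxy-4-(2,4,6-trimethoxyphenoxy)phenoxy]-2,6-dimethoxyphenoxy}-2,3,4-trimethoxyphenol; 19 4-[4-(4-bromo-2,6-dimethoxyphenoxy)-2,6-dimethoxyphenoxy]-2,6-dimethoxybenzaldehyde
Product: 20 heptamer aldehyde ABCDEFG (the hydroxyl oxygen of 14 bonded to the former C–Br carbon of 19; sixteen OMe; formyl on ring G)
Conditions: CuI (20 mol %), picolinic acid (40 mol %), K3PO4 (2 equiv), DMSO, 90 °C, argon
Reagents that add atoms: none
Why: Ullmann-type diaryl ether coupling catalysed by monovalent copper: the picolinate-ligated copper phenoxide of the hindered phenol couples with the unhindered aryl bromide (the combination of partners this ligand system is known to tolerate), and the ring G aldehyde is a spectator; no stereocentre.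

Step 12
Reactants: 20 heptamer aldehyde ABCDEFG
Product: 22 heptamer phenol ABCDEFG (sixteen OMe; free OH on ring G between its two OMe), via heptamer aryl formate 21 (not isolated)
Conditions: mCPBA (1.3 equiv), CH2Cl2, 0 °C to rt; then K2CO3 (cat.), MeOH, rt
Reagents that add atoms: mCPBA (3-chloroperoxybenzoic acid), O=C(OO)c1cccc(Cl)c1
Why: Baeyer–Villiger (Dakin-type) oxidation of the only carbonyl group, with the same aryl migration as in step 2; no stereocentre.

Step 13
Reactants: 22 heptamer phenol ABCDEFG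
Product: 23 CNP0304148.0 (target; seventeen free OH)
Conditions: BBr3 (40 equiv), CH2Cl2, −78 °C to rt, argon; then degassed MeOH/H2O; Sephadex LH-20
Reagents that add atoms: none
Why: Lewis-acid ether cleavage: BBr3 cleaves aryl methyl ethers by bromide attack at methyl and leaves diaryl ether bonds intact, so all sixteen OMe groups become OH; the achiral target has no stereocentre to set.

**Compound list**

1 | 2,4,6-trimethoxyphenol | COc1cc(OC)c(O)c(OC)c1 | starting material
2 | 4-fluoro-2,6-dimethoxybenzaldehyde | COc1cc(F)cc(OC)c1C=O | starting material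
3 | 2,6-dimethoxy-4-(2,4,6-trimethoxyphenoxy)benzaldehyde | COc1cc(OC)c(Oc2cc(OC)c(C=O)c(OC)c2)c(OC)c1 | intermediate
4 | AB aryl formate: 2,6-dimethoxy-4-(2,4,6-trimethoxyphenoxy)phenyl formate | COc1cc(OC)c(Oc2cc(OC)c(OC=O)c(OC)c2)c(OC)c1 | intermediate
5 | 2,6-dimethoxy-4-(2,4,6-trimethoxyphenoxy)phenol | COc1cc(OC)c(Oc2cc(OC)c(O)c(OC)c2)c(OC)c1 | intermediate
6 | 4-[2,6-dimethoxy-4-(2,4,6-trimethoxyphenoxy)phenoxy]-2,6-dimethoxybenzaldehyde | COc1cc(OC)c(Oc2cc(OC)c(Oc3cc(OC)c(C=O)c(OC)c3)c(OC)c2)c(OC)c1 | intermediate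
7 | ABC aryl formate: formate ester of 8 | COc1cc(OC)c(Oc2cc(OC)c(Oc3cc(OC)c(OC=O)c(OC)c3)c(OC)c2)c(OC)c1 | intermediate
8 | 4-[2,6-dimethoxy-4-(2,4,6-trimethoxyphenoxy)phenoxy]-2,6-dimethoxyphenol | COc1cc(OC)c(Oc2cc(OC)c(Oc3cc(OC)c(O)c(OC)c3)c(OC)c2)c(OC)c1 | intermediate
9 | 5-fluoro-1,2,3-trimethoxybenzene | COc1cc(F)cc(OC)c1OC | starting material
10 | chloro(methoxy)methyl arene: 1-[chloro(methoxy)methyl]-6-fluoro-2,3,4-trimethoxybenzene (racemic) | COC(Cl)c1c(F)cc(OC)c(OC)c1OC | intermediate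
11 | 6-fluoro-2,3,4-trimethoxybenzaldehyde | COc1cc(F)c(C=O)c(OC)c1OC | intermediate
12 | 6-{4-[2,6-dimethoxy-4-(2,4,6-trimethoxyphenoxy)phenoxy]-2,6-dimethoxyphenoxy}-2,3,4-trimethoxybenzaldehyde | COc1cc(OC)c(Oc2cc(OC)c(Oc3cc(OC)c(Oc4cc(OC)c(OC)c(OC)c4C=O)c(OC)c3)c(OC)c2)c(OC)c1 | intermediate
13 | ABCD aryl formate: formate ester of 14 | COc1cc(OC)c(Oc2cc(OC)c(Oc3cc(OC)c(Oc4cc(OC)c(OC)c(OC)c4OC=O)c(OC)c3)c(OC)c2)c(OC)c1 | intermediate
14 | 6-{4-[2,6-dimethoxy-4-(2,4,6-trimethoxyphenoxy)phenoxy]-2,6-dimethoxyphenoxy}-2,3,4-trimethoxyphenol | COc1cc(OC)c(Oc2cc(OC)c(Oc3cc(OC)c(Oc4cc(OC)c(OC)c(OC)c4O)c(OC)c3)c(OC)c2)c(OC)c1 | intermediate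
15 | 4-bromo-2,6-dimethoxyphenol | COc1cc(Br)cc(OC)c1O | starting material
16 | 4-(4-bromo-2,6-dimethoxyphenoxy)-2,6-dimethoxybenzaldehyde | COc1cc(Br)cc(OC)c1Oc1cc(OC)c(C=O)c(OC)c1 | intermediate
17 | bromo EF aryl formate: formate ester of 18 | COc1cc(Br)cc(OC)c1Oc1cc(OC)c(OC=O)c(OC)c1 | intermediate
18 | 4-(4-bromo-2,6-dimethoxyphenoxy)-2,6-dimethoxyphenol | COc1cc(Br)cc(OC)c1Oc1cc(OC)c(O)c(OC)c1 | intermediate
19 | 4-[4-(4-bromo-2,6-dimethoxyphenoxy)-2,6-dimethoxyphenoxy]-2,6-dimethoxybenzaldehyde | COc1cc(Br)cc(OC)c1Oc1cc(OC)c(Oc2cc(OC)c(C=O)c(OC)c2)c(OC)c1 | intermediate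
20 | heptamer aldehyde ABCDEFG (sixteen OMe, formyl on ring G) | COc1cc(OC)c(Oc2cc(OC)c(Oc3cc(OC)c(Oc4cc(OC)c(OC)c(OC)c4Oc4cc(OC)c(Oc5cc(OC)c(Oc6cc(OC)c(C=O)c(OC)c6)c(OC)c5)c(OC)c4)c(OC)c3)c(OC)c2)c(OC)c1 | intermediate
21 | heptamer aryl formate: formate ester of 22 | COc1cc(OC)c(Oc2cc(OC)c(Oc3cc(OC)c(Oc4cc(OC)c(OC)c(OC)c4Oc4cc(OC)c(Oc5cc(OC)c(Oc6cc(OC)c(OC=O)c(OC)c6)c(OC)c5)c(OC)c4)c(OC)c3)c(OC)c2)c(OC)c1 | intermediate
22 | heptamer phenol ABCDEFG (sixteen OMe, one OH on ring G) | COc1cc(OC)c(Oc2cc(OC)c(Oc3cc(OC)c(Oc4cc(OC)c(OC)c(OC)c4Oc4cc(OC)c(Oc5cc(OC)c(Oc6cc(OC)c(O)c(OC)c6)c(OC)c5)c(OC)c4)c(OC)c3)c(OC)c2)c(OC)c1 | intermediate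
23 | CNP0304148.0 (achiral) | Oc1cc(O)c(Oc2cc(O)c(Oc3cc(O)c(Oc4cc(O)c(O)c(O)c4Oc4cc(O)c(Oc5cc(O)c(Oc6cc(O)c(O)c(O)c6)c(O)c5)c(O)c4)c(O)c3)c(O)c2)c(O)c1 | target

**Step count and risks**

Total step count: 13. Longest linear sequence: 9 steps (1, 2, 3, 4, 6, 7, 11, 12, 13).

Steps most likely to fail:

Step 6. The ortho-fluoro aldehyde 11 is a weak SNAr acceptor (its formyl group is damped by ortho and para methoxy groups) and the nucleophile is hindered. The fallback replaces SNAr by a copper-catalysed coupling and sets out from 8. Commercial 5-bromo-1,2,3-trimethoxybenzene is formylated under the conditions of step 5 through 1-bromo-2-[chloro(methoxy)methyl]-3,4,5-trimethoxybenzene F1 to 6-bromo-2,3,4-trimethoxybenzaldehyde F2. Then 8 and F2 are joined with CuI, picolinic acid and K3PO4 in DMSO at 90 °C, where the ortho formyl group assists the copper step. This gives 12, and the route resumes at step 7.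

Step 11. The phenol of 14 is flanked by a methoxy and a bulky aryloxy group, both partners are large, and its phenoxide could in principle attack ring G of 19 para to the formyl group. The fallback drops the metal-catalysed union (and steps 8–10) and grows the second arm one ring at a time by the relay of steps 1 and 2, setting out from 14. Compound 14 and 2 (Cs2CO3, DMSO, 120 °C) give pentamer aldehyde F3. mCPBA, then K2CO3 in MeOH, gives pentamer phenol F5 through pentamer aryl formate F4. A second SNAr with 2 gives hexamer aldehyde F6, and oxidation gives hexamer phenol F8 through hexamer aryl formate F7. A third SNAr of F8 with 2 gives 20, and the route resumes at step 12.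

Step 13. Sixteen ether cleavages must all go to completion, and the product is a very polar, air-sensitive polyphenol that is hard to free from boron salts. The fallback isolates it as a stable derivative and sets out from 22. After the BBr3 cleavage and methanol quench the crude material is not purified but acetylated (Ac2O, pyridine, DMAP cat., rt) to heptadecaacetate F9, which is purified on silica. Acid methanolysis (HCl generated from catalytic AcCl in degassed MeOH, rt, argon) then removes the acetates and evaporation leaves 23.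

**Further compounds**

F1 | step 6 | 1-bromo-2-[chloro(methoxy)methyl]-3,4,5-trimethoxybenzene (racemic) | COC(Cl)c1c(Br)cc(OC)c(OC)c1OC
F2 | step 6 | 6-bromo-2,3,4-trimethoxybenzaldehyde | COc1cc(Br)c(C=O)c(OC)c1OC
F3 | step 11 | pentamer aldehyde (14 O-arylated by the C–F carbon of 2) | COc1cc(OC)c(Oc2cc(OC)c(Oc3cc(OC)c(Oc4cc(OC)c(OC)c(OC)c4Oc4cc(OC)c(C=O)c(OC)c4)c(OC)c3)c(OC)c2)c(OC)c1
F4 | step 11 | pentamer aryl formate | COc1cc(OC)c(Oc2cc(OC)c(Oc3cc(OC)c(Oc4cc(OC)c(OC)c(OC)c4Oc4cc(OC)c(OC=O)c(OC)c4)c(OC)c3)c(OC)c2)c(OC)c1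
F5 | step 11 | pentamer phenol | COc1cc(OC)c(Oc2cc(OC)c(Oc3cc(OC)c(Oc4cc(OC)c(OC)c(OC)c4Oc4cc(OC)c(O)c(OC)c4)c(OC)c3)c(OC)c2)c(OC)c1
F6 | step 11 | hexamer aldehyde | COc1cc(OC)c(Oc2cc(OC)c(Oc3cc(OC)c(Oc4cc(OC)c(OC)c(OC)c4Oc4cc(OC)c(Oc5cc(OC)c(C=O)c(OC)c5)c(OC)c4)c(OC)c3)c(OC)c2)c(OC)c1
F7 | step 11 | hexamer aryl formate | COc1cc(OC)c(Oc2cc(OC)c(Oc3cc(OC)c(Oc4cc(OC)c(OC)c(OC)c4Oc4cc(OC)c(Oc5cc(OC)c(OC=O)c(OC)c5)c(OC)c4)c(OC)c3)c(OC)c2)c(OC)c1
F8 | step 11 | hexamer phenol | COc1cc(OC)c(Oc2cc(OC)c(Oc3cc(OC)c(Oc4cc(OC)c(OC)c(OC)c4Oc4cc(OC)c(Oc5cc(OC)c(O)c(OC)c5)c(OC)c4)c(OC)c3)c(OC)c2)c(OC)c1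
F9 | step 13 | heptadecaacetate of 23 | CC(=O)Oc1cc(OC(C)=O)c(Oc2cc(OC(C)=O)c(Oc3cc(OC(C)=O)c(Oc4cc(OC(C)=O)c(OC(C)=O)c(OC(C)=O)c4Oc4cc(OC(C)=O)c(Oc5cc(OC(C)=O)c(Oc6cc(OC(C)=O)c(OC(C)=O)c(OC(C)=O)c6)c(OC(C)=O)c5)c(OC(C)=O)c4)c(OC(C)=O)c3)c(OC(C)=O)c2)c(OC(C)=O)c1
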